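**Route overview**

- Labdane numbering is used: C20 on C10, C18/C19 on C4, C17 the epoxide CH2, C11/C12 the tetrahydrofuran CH2 groups, C13 the bis-spiro carbon, C14/C15/C16 the butyrolactone CH2, OCH2 and C=O; α is the face opposite C20.
- Enabling feature: the ring O–C9–C11–C12–C13 carries C8 (ring B, ketone level) and C16 (lactone carbonyl) cis, one on each carbon next to oxygen. A C8=C16 bond would therefore make it a 7-oxabicyclo[2.2.1]heptene, the adduct of a 2,5-disubstituted furan and an alkyne.
- Cuts, in retrosynthetic order: C8–C17 and C8–O of the epoxide; the C19 lactone O–C6 bond; the C16–O(C15) lactone bond with C8 and C16 rejoined as an alkene; C9–C8 and C13–C16 (furan plus alkyne); then C4–C18, C5–C6, C4–C19 and C10–C9 on ring A.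
- Forward order: furan and ring A are joined at C10; ring A is dressed with C19, the C6–C7–C8–C16 chain and C18; the cycloaddition closes ring B and the oxygen bridge; hydrogenation and ozonolysis open the temporary carbocycle and close the butyrolactone; the 19,6-lactone and the epoxide follow.
- Stereochemistry: C10 from the chiral copper catalyst; C5 from conjugate addition anti to the furyl group; C4 from α-face enolate methylation; C9 and C13 together in the cycloaddition; C6 from delivery by the axial C19 acid; C8 from equatorial attack of a sulfur ylide.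

Key step: step 9

Remark: the conjugate adduct of step 5 is drawn as its C4-equatorial ester; either C4 epimer gives the same enolate in step 6.

**Route**

Step 1
Reactants: 1 2-(furan-2-yl)ethanol
Product: 2 2-[2-(benzyloxy)ethyl]furan
Conditions: NaH, BnBr, Bu4NI (cat.), THF, 0 °C → rt
Reagents that add atoms: benzyl bromide, BrCc1ccccc1
Why: Williamson etherification of a primary alkoxide; the benzyl ether should survive the organolithium, organoaluminium, Grignard and enolate steps and leave later by hydrogenolysis.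

Step 2
Reactants: 2 2-[2-(benzyloxy)ethyl]furan; 3 3-methylcyclohex-2-en-1-one
Product: 7 (S)-triethyl({3-[5-(2-benzyloxyethyl)furan-2-yl]-3-methylcyclohex-1-en-1-yl}oxy)silane, via lithiofuran 4 (not isolated), via furyl(dimethyl)alane 5 (not isolated), via aluminium enolate 6 (not isolated)
Conditions: 2, n-BuLi, THF, −78 → 0 °C; Me2AlCl, −78 °C → rt; then 3, Cu(OTf)2 (5 mol %), silver carbene complex made from a chiral sulfonate-bearing imidazolinium salt and Ag2O (2.5 mol %), THF, −30 °C; Et3SiOTf, −30 → 0 °C
Reagents that add atoms: triethylsilyl trifluoromethanesulfonate, CC[Si](CC)(CC)OS(=O)(=O)C(F)(F)F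
Why: Lithiation of the 2-alkylfuran at its free α position, Li-to-Al exchange and NHC–Cu-catalysed asymmetric conjugate addition of the heteroaryl(dimethyl)alane to the β-methyl enone are established for quaternary centres; the catalyst enantiomer is chosen to make C10 (S), and O-silylation of the aluminium enolate fixes the enolate double bond at C4=C5.

Step 3
Reactants: 7 (S)-triethylsilyl enol ether
Product: 9 (S)-3-[5-(2-benzyloxyethyl)furan-2-yl]-3-methylcyclohex-1-en-1-yl trifluoromethanesulfonate, via lithium enolate 8 (not isolated)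
Conditions: MeLi, THF, 0 °C → rt; then Comins' reagent, −78 → 0 °C
Reagents that add atoms: Comins' reagent [N-(5-chloropyridin-2-yl)-1,1,1-trifluoro-N-(trifluoromethylsulfonyl)methanesulfonamide], O=S(=O)(N(c1ccc(Cl)cn1)S(=O)(=O)C(F)(F)F)C(F)(F)F
Why: Methyllithium attacks silicon and frees the lithium enolate without proton exchange, so O-triflation should give the enol triflate with the double bond still at C4=C5.

Step 4
Reactants: 9 enol triflate
Product: 10 benzyl (S)-3-[5-(2-benzyloxyethyl)furan-2-yl]-3-methylcyclohex-1-ene-1-carboxylate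
Conditions: Pd(OAc)2 (5 mol %), dppp, CO (1 atm), BnOH, Et3N, DMF, 70 °C
Reagents that add atoms: carbon monoxide, [C-]#[O+]; benzyl alcohol, OCc1ccccc1
Why: Palladium-catalysed alkoxycarbonylation (oxidative addition of zerovalent palladium to the enol triflate, CO insertion, capture of the acyl-palladium by benzyl alcohol) should install C19 as an ester that hydrogenolysis removes later.

Step 5
Reactants: 10 benzyl enoate; 11 (4-bromobut-1-yn-1-yl)trimethylsilane
Product: 14 benzyl (1R,2S,3S)-3-[5-(2-benzyloxyethyl)furan-2-yl]-3-methyl-2-[4-(trimethylsilyl)but-3-yn-1-yl]cyclohexane-1-carboxylate, via Grignard reagent 12 (not isolated), via silyl ketene acetal 13 (not isolated)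
Conditions: 11, Mg, THF, rt; then 10, CuI (10 mol %), Me3SiCl, THF, −78 → −20 °C; aq. NH4Cl
Reagents that add atoms: none
Why: Copper-catalysed, Me3SiCl-accelerated conjugate addition of a Grignard reagent to an enoate; the cuprate should enter C5 antiperiplanar to the pseudoaxial furyl group on the neighbouring quaternary C10 (Felkin–Anh-type approach anti to the larger sp2 substituent), placing the chain trans to the furan and cis to the C10 methyl, while the configuration at C4 after protonation does not matter.

Step 6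
Reactants: 14 conjugate adduct
Product: 16 benzyl (1S,2R,3S)-3-[5-(2-benzyloxyethyl)furan-2-yl]-1,3-dimethyl-2-[4-(trimethylsilyl)but-3-yn-1-yl]cyclohexane-1-carboxylate, via lithium ester enolate 15 (not isolated)
Conditions: LiN(iPr)2, THF, −78 °C; MeI, DMPU, −78 → 0 °C
Reagents that add atoms: iodomethane, CI
Why: Ester enolate alkylation; methyl iodide should attack the exocyclic enolate from the α face, trans to the vicinal C5 chain and away from the syn-axial C10 methyl, as in C4 methylations of podocarpate-type esters, leaving C19 axial (β) and C18 equatorial (α).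

Step 7
Reactants: 16 C4-quaternary ester
Product: 17 benzyl (1S,2R,3S)-3-[5-(2-benzyloxyethyl)furan-2-yl]-2-(but-3-yn-1-yl)-1,3-dimethylcyclohexane-1-carboxylate
Conditions: K2CO3 (cat.), MeOH–THF, rt
Reagents that add atoms: none
Why: Carbonate-catalysed methanolysis cleaves only the alkynyl C–Si bond; the neopentyl-type benzyl ester is too hindered to transesterify.

Step 8
Reactants: 17 terminal alkyne
Product: 19 benzyl (1S,2R,3S)-3-[5-(2-benzyloxyethyl)furan-2-yl]-1,3-dimethyl-2-[4-(4-methylbenzenesulfonyl)but-3-yn-1-yl]cyclohexane-1-carboxylate, via (E)-β-iodovinyl sulfone 18 (not isolated)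
Conditions: TsI (freshly made from sodium p-toluenesulfinate and I2), CH2Cl2, visible light, rt; evaporate; K2CO3, acetone, 50 °C
Reagents that add atoms: p-toluenesulfonyl iodide, Cc1ccc(cc1)S(=O)(=O)I
Why: Radical-chain iodosulfonylation puts the tosyl group on the terminal alkyne carbon and iodine on the internal one (iodine transfer from TsI should outrun any cyclisation of the vinyl radical), and carbonate then removes HI by an E1cB-type dehydroiodination; amine bases are avoided because they isomerise propargylic sulfones to allenyl sulfones.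

Step 9
Reactants: 19 furan-tethered acetylenic p-tolyl sulfone
Product: 20 benzyl (4S,5R,9S,10S,13S)-15-benzyloxy-9,13-epoxy-16-(4-methylbenzenesulfonyl)-17-nor-8,16-cyclolabda-8(16),11-dien-19-oate (7-oxanorbornadiene cycloadduct; ring B closed)
Conditions: toluene (0.01 M, degassed), BHT (cat.), 110 °C, sealed tube
Reagents that add atoms: none
Why: A concerted, thermally allowed [4+2] cycloaddition of normal electron demand joins the electron-rich 2,5-dialkylfuran (diene C9=C11–C12=C13) to the sulfonyl-activated alkyne C8≡C16, forming C9–C8 and C13–C16 in one suprafacial event; the closest known reaction types are the intramolecular Diels–Alder reaction of furans with tethered activated alkynes and the cycloaddition of 2,5-dialkylfurans with acetylenic sulfones. Ring B closes as a six-membered carbocycle through the chair-like C10–C5–C6–C7 tether, which the ring A chair holds in place by the trans-diequatorial furyl group and chain next to quaternary C10; the same event closes the carbocycle C9–C8–C16–C13–C12–C11 across which the furan oxygen becomes the bridge of a 7-oxabicyclo[2.2.1]heptadiene. C13 follows C9 because the alkyne adds to one face of the planar furan, so the only open question is which furan face reacts, that is, the configuration of C9 relative to C10 and C5. The required face places the bridging oxygen axial on ring B and anti to the axial C10 methyl with C11 equatorial; this matches the preferred furan rotamer (methyl eclipsing C9=C11, oxygen turned away) and the less crowded chair-like transition state, since an axial C11 would clash with H5 and the axial C7 hydrogen, but the bias is modest. The step also needs cycloaddition to win over propargyl-to-allenyl isomerisation and over ring opening of the adduct, which neutral base-free toluene, a radical inhibitor and two fully substituted bridgeheads (no hydrogen to lose towards a phenol) should secure.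

Step 10
Reactants: 20 oxanorbornadiene cycloadduct
Product: 21 (4S,5R,9S,10S,13R)-9,13-epoxy-15-hydroxy-16-(4-methylbenzenesulfonyl)-17-nor-8,16-cyclolabd-8(16)-en-19-oic acid
Conditions: H2 (1 atm), Pd/C, EtOAc–EtOH, rt
Reagents that add atoms: none
Why: The strained cis-disubstituted C11=C12 bond should hydrogenate far faster than the tetrasubstituted sulfonyl-bearing C8=C16 bond, and the same catalyst removes the benzyl ester and benzyl ether by hydrogenolysis; saturating C11–C12 also closes the way back to the furan.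

Step 11
Reactants: 21 hydroxy acid vinyl sulfone
Product: 23 (4S,5R,9S,10S,13R)-9,13-epoxy-8-oxo-17-norlabdane-16,15-olide-19-oic acid, via keto acyl sulfone 22 (not isolated)
Conditions: O3, CH2Cl2–MeOH, −78 °C; Me2S, −78 °C → rt
Reagents that add atoms: ozone, [O-][O+]=O
Why: Ozonolysis (Criegee cleavage) of the strained vinyl sulfone gives the C8 ketone and a C16 acyl sulfone, an activated acyl donor that the C15 hydroxyl should capture in a 5-exo-trig acyl substitution with loss of p-toluenesulfinate, closing the spiro-butyrolactone without touching C9 or C13.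

Step 12
Reactants: 23 keto lactone acid
Product: 25 (4S,5R,9S,10S,13R)-9,13-epoxy-8-oxo-17-norlabd-6-ene-16,15-olide-19-oic acid, via bis(trimethylsilyl) derivative 24 (not isolated)
Conditions: Me3SiOTf, Et3N, CH2Cl2, 0 °C; then Pd(OAc)2, MeCN, rt; aqueous work-up
Reagents that add atoms: none
Why: Enolisation is possible only towards C7 (C9, C4 and C13 carry no hydrogen), and Saegusa–Ito oxidation of the silyl enol ether by divalent palladium (β-hydride loss from C6) should give the C6=C7 enone, the silyl ester falling off on work-up.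

Step 13
Reactants: 25 enone acid
Product: 26 (4S,5R,6R,9S,10S,13R)-9,13-epoxy-8-oxo-17-norlabdane-19,6:16,15-diolide
Conditions: TsOH·H2O (cat.), CH2Cl2, rt
Reagents that add atoms: none
Why: Acid-catalysed intramolecular oxa-Michael addition; the axial C19 carboxyl group lies over the β face of C6 and can add only there, closing the cis-bridged γ-lactone (5-exo-trig) and setting C6 as (R).

Step 14
Reactants: 26 keto dilactone
Product: 28 (4S,5R,6R,8R,9S,10S,13R)-8,17:9,13-diepoxylabdane-19,6:16,15-diolide (CNP0105047.2), via sulfonium betaine 27 (not isolated)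
Conditions: Me3S+ I−, KN(SiMe3)2, THF, −20 °C; then 26, −78 → −20 °C
Reagents that add atoms: trimethylsulfonium iodide, C[S+](C)C.[I-]
Why: Corey–Chaykovsky epoxidation; the ylide carbon should attack the C8 carbonyl along the equatorial α trajectory because the axial β face is closed by the syn-axial C10 methyl and C6 oxygen, and the β-alkoxide then displaces dimethyl sulfide to give the epoxide with oxygen β and C17 α, low temperature holding back β-elimination of the C6 acyloxy group.

**Compound list**

1 | 2-(furan-2-yl)ethanol | OCCc1ccco1 | starting material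
2 | 2-[2-(benzyloxy)ethyl]furan | c1ccc(CCOCc2ccccc2)o1 | intermediate
3 | 3-methylcyclohex-2-en-1-one | CC1=CC(=O)CCC1 | starting material
4 | [5-(2-benzyloxyethyl)furan-2-yl]lithium | [Li]c1ccc(CCOCc2ccccc2)o1 | intermediate (not isolated)
5 | [5-(2-benzyloxyethyl)furan-2-yl]dimethylalane | C[Al](C)c1ccc(CCOCc2ccccc2)o1 | intermediate (not isolated)
6 | dimethylaluminium enolate of (S)-3-[5-(2-benzyloxyethyl)furan-2-yl]-3-methylcyclohexanone (enolate towards C5) | C[C@]1(c2ccc(CCOCc3ccccc3)o2)CCCC(O[Al](C)C)=C1 | intermediate (not isolated)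
7 | (S)-triethyl({3-[5-(2-benzyloxyethyl)furan-2-yl]-3-methylcyclohex-1-en-1-yl}oxy)silane | C[C@]1(c2ccc(CCOCc3ccccc3)o2)CCCC(O[Si](CC)(CC)CC)=C1 | intermediate
8 | lithium enolate corresponding to 7 | C[C@]1(c2ccc(CCOCc3ccccc3)o2)CCCC(O[Li])=C1 | intermediate (not isolated)
9 | (S)-3-[5-(2-benzyloxyethyl)furan-2-yl]-3-methylcyclohex-1-en-1-yl trifluoromethanesulfonate | C[C@]1(c2ccc(CCOCc3ccccc3)o2)CCCC(OS(=O)(=O)C(F)(F)F)=C1 | intermediate
10 | benzyl (S)-3-[5-(2-benzyloxyethyl)furan-2-yl]-3-methylcyclohex-1-ene-1-carboxylate | C[C@]1(c2ccc(CCOCc3ccccc3)o2)CCCC(C(=O)OCc2ccccc2)=C1 | intermediate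
11 | (4-bromobut-1-yn-1-yl)trimethylsilane | C[Si](C)(C)C#CCCBr | starting material
12 | [4-(trimethylsilyl)but-3-yn-1-yl]magnesium bromide | C[Si](C)(C)C#CCC[Mg]Br | intermediate (not isolated)
13 | benzyl trimethylsilyl ketene acetal of the conjugate adduct (C4=C19; chain on C5 trans to furyl) | C[C@]1(c2ccc(CCOCc3ccccc3)o2)CCCC(=C(O[Si](C)(C)C)OCc2ccccc2)[C@@H]1CCC#C[Si](C)(C)C | intermediate (not isolated)
14 | benzyl (1R,2S,3S)-3-[5-(2-benzyloxyethyl)furan-2-yl]-3-methyl-2-[4-(trimethylsilyl)but-3-yn-1-yl]cyclohexane-1-carboxylate (chain trans to furyl; ester drawn equatorial) | C[C@]1(c2ccc(CCOCc3ccccc3)o2)CCC[C@@H](C(=O)OCc2ccccc2)[C@@H]1CCC#C[Si](C)(C)C | intermediate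
15 | lithium ester enolate of 14 | C[C@]1(c2ccc(CCOCc3ccccc3)o2)CCCC(=C(O[Li])OCc2ccccc2)[C@@H]1CCC#C[Si](C)(C)C | intermediate (not isolated)
16 | benzyl (1S,2R,3S)-3-[5-(2-benzyloxyethyl)furan-2-yl]-1,3-dimethyl-2-[4-(trimethylsilyl)but-3-yn-1-yl]cyclohexane-1-carboxylate (ester axial, cis to the C10 methyl) | C[C@]1(c2ccc(CCOCc3ccccc3)o2)CCC[C@](C)(C(=O)OCc2ccccc2)[C@@H]1CCC#C[Si](C)(C)C | intermediate
17 | benzyl (1S,2R,3S)-3-[5-(2-benzyloxyethyl)furan-2-yl]-2-(but-3-yn-1-yl)-1,3-dimethylcyclohexane-1-carboxylate | C[C@]1(c2ccc(CCOCc3ccccc3)o2)CCC[C@](C)(C(=O)OCc2ccccc2)[C@@H]1CCC#C | intermediate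
18 | (E)-β-iodovinyl sulfone from 17 (iodine on C8, tosyl on C16, trans) | C[C@]1(c2ccc(CCOCc3ccccc3)o2)CCC[C@](C)(C(=O)OCc2ccccc2)[C@@H]1CC/C(I)=C\S(=O)(=O)c1ccc(C)cc1 | intermediate (not isolated)
19 | benzyl (1S,2R,3S)-3-[5-(2-benzyloxyethyl)furan-2-yl]-1,3-dimethyl-2-[4-(4-methylbenzenesulfonyl)but-3-yn-1-yl]cyclohexane-1-carboxylate | C[C@]1(c2ccc(CCOCc3ccccc3)o2)CCC[C@](C)(C(=O)OCc2ccccc2)[C@@H]1CCC#CS(=O)(=O)c1ccc(C)cc1 | intermediate
20 | benzyl (4S,5R,9S,10S,13S)-15-benzyloxy-9,13-epoxy-16-(4-methylbenzenesulfonyl)-17-nor-8,16-cyclolabda-8(16),11-dien-19-oate (oxygen bridge α at C9) | C[C@@]12CCC[C@](C)(C(=O)OCc5ccccc5)[C@@H]2CCC3=C(S(=O)(=O)c5ccc(C)cc5)[C@]4(CCOCc5ccccc5)C=C[C@]13O4 | intermediate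
21 | (4S,5R,9S,10S,13R)-9,13-epoxy-15-hydroxy-16-(4-methylbenzenesulfonyl)-17-nor-8,16-cyclolabd-8(16)-en-19-oic acid | C[C@@]12CCC[C@](C)(C(=O)O)[C@@H]2CCC3=C(S(=O)(=O)c5ccc(C)cc5)[C@]4(CCO)CC[C@]13O4 | intermediate
22 | (4S,5R,9S,10S,13R)-9,13-epoxy-15-hydroxy-8,16-dioxo-16-(4-methylbenzenesulfonyl)-17-norlabdan-19-oic acid (C16 acyl sulfone) | C[C@@]12CCC[C@](C)(C(=O)O)[C@@H]2CCC(=O)[C@]13CC[C@@](CCO)(C(=O)S(=O)(=O)c4ccc(C)cc4)O3 | intermediate (not isolated)
23 | (4S,5R,9S,10S,13R)-9,13-epoxy-8-oxo-17-norlabdane-16,15-olide-19-oic acid | C[C@@]12CCC[C@](C)(C(=O)O)[C@@H]2CCC(=O)[C@]13CC[C@]1(CCOC1=O)O3 | intermediate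
24 | trimethylsilyl ester and C7=C8 trimethylsilyl enol ether of 23 | C[C@@]12CCC[C@](C)(C(=O)O[Si](C)(C)C)[C@@H]2CC=C(O[Si](C)(C)C)[C@]13CC[C@]1(CCOC1=O)O3 | intermediate (not isolated)
25 | (4S,5R,9S,10S,13R)-9,13-epoxy-8-oxo-17-norlabd-6-ene-16,15-olide-19-oic acid | C[C@@]12CCC[C@](C)(C(=O)O)[C@@H]2C=CC(=O)[C@]13CC[C@]1(CCOC1=O)O3 | intermediate
26 | (4S,5R,6R,9S,10S,13R)-9,13-epoxy-8-oxo-17-norlabdane-19,6:16,15-diolide | C[C@@]12CCC[C@]3(C)C(=O)O[C@H](CC(=O)[C@]14CC[C@]1(CCOC1=O)O4)[C@H]23 | intermediate
27 | sulfonium betaine (C8 β-alkoxide, α-CH2–S+Me2) | C[C@@]12CCC[C@]3(C)C(=O)O[C@H](C[C@@]([O-])(C[S+](C)C)[C@]14CC[C@]1(CCOC1=O)O4)[C@H]23 | intermediate (not isolated)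
28 | (4S,5R,6R,8R,9S,10S,13R)-8,17:9,13-diepoxylabdane-19,6:16,15-diolide (CNP0105047.2) | C[C@@]12CCC[C@]3(C)C(=O)O[C@H](C[C@@]4(CO4)[C@]14CC[C@]1(CCOC1=O)O4)[C@H]23 | target

**Count**

Total step count: 14. Longest linear sequence: 14 steps (1 to 28); compounds 3 and 11 are bought and enter directly.

**Steps most likely to fail**

1. Step 9 (cycloaddition). The ring closure through a four-carbon tether may be slow enough that propargyl-to-allenyl isomerisation and decomposition of the acetylenic sulfone overtake it, or the furan face may be chosen poorly at the temperature required. The fallback sets out from 17 and returns at 23.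
   - Alkyne 17 is deprotonated (LiN(iPr)2, THF, −78 °C) and acylated with methyl chloroformate to the methyl alkynoate F1, which cannot isomerise to a sulfonyl allene.
   - F1 is cyclised under Lewis-acid activation (Me2AlCl, CH2Cl2, −78 → 0 °C), a known low-temperature mode for furan–ynoate intramolecular Diels–Alder reactions, to the oxanorbornadiene ester F2.
   - H2 over Pd/C saturates C11=C12 and removes both benzyl groups, giving the hydroxy acid enoate F3.
   - Ozonolysis (O3, then Me2S) gives the C8 ketone with a C16 α-keto ester, F4.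
   - LiOH, then H2O2, cleaves the α-keto acid oxidatively with loss of CO2, and acidification closes the butyrolactone to give 23.

2. Step 5 (conjugate addition). Addition at the β-carbon next to quaternary C10 may be sluggish, 1,2-attack on the ester may compete, or attack anti to the furyl group may not dominate. The fallback sets out from 9 and returns at 16; it addresses reactivity, and the lower temperature it allows should also sharpen facial selectivity.
   - Palladium-catalysed formylation of 9 (Pd(OAc)2, dppp, CO, Et3SiH, Et3N, DMF) gives the enal F5, a much stronger acceptor.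
   - Grignard reagent 12 with CuBr·SMe2 and Me3SiCl at −78 °C, then hydrolytic work-up, gives the aldehyde F6.
   - KOt-Bu and MeI methylate the α-carbon under the same facial bias as step 6, giving the quaternary aldehyde F7.
   - Pinnick oxidation (NaClO2, NaH2PO4, excess 2-methyl-2-butene to protect the furan) gives the carboxylic acid F8.
   - BnBr and K2CO3 in DMF give 16.

3. Step 14 (epoxidation). The basic ylide may enolise the ketone towards C7 and expel the C6 acyloxy group, or may react too slowly at the hindered carbonyl. The fallback sets out from 26 and returns at 28.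
   - The non-basic organocerium reagent from (isopropoxydimethylsilyl)methylmagnesium chloride and CeCl3 (THF, −78 °C) adds along the same equatorial α trajectory to give the β-hydroxysilane F9.
   - Tamao oxidation (KF, KHCO3, H2O2, THF–MeOH) gives the 8β,17-diol F10.
   - Selective sulfonylation of the primary hydroxyl (TsCl, pyridine, 0 °C) gives the primary tosylate F11.
   - DBU in CH2Cl2 closes the epoxide by displacement at C17 with retention at C8, giving 28.

**Further compounds**

F1 | step 9 | methyl alkynoate: benzyl (1S,2R,3S)-3-[5-(2-benzyloxyethyl)furan-2-yl]-2-(5-methoxy-5-oxopent-3-yn-1-yl)-1,3-dimethylcyclohexane-1-carboxylate | C[C@]1(c2ccc(CCOCc3ccccc3)o2)CCC[C@](C)(C(=O)OCc2ccccc2)[C@@H]1CCC#CC(=O)OC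
F2 | step 9 | oxanorbornadiene ester (analogue of 20 with CO2Me on C16 in place of the sulfonyl group) | C[C@@]12CCC[C@](C)(C(=O)OCc5ccccc5)[C@@H]2CCC3=C(C(=O)OC)[C@]4(CCOCc5ccccc5)C=C[C@]13O4
F3 | step 9 | hydroxy acid enoate (analogue of 21 with CO2Me on C16) | C[C@@]12CCC[C@](C)(C(=O)O)[C@@H]2CCC3=C(C(=O)OC)[C@]4(CCO)CC[C@]13O4
F4 | step 9 | C8 ketone with C16 α-keto methyl ester, free C15 hydroxyl and C19 acid | C[C@@]12CCC[C@](C)(C(=O)O)[C@@H]2CCC(=O)[C@]13CC[C@@](CCO)(C(=O)C(=O)OC)O3
F5 | step 5 | (S)-3-[5-(2-benzyloxyethyl)furan-2-yl]-3-methylcyclohex-1-ene-1-carbaldehyde | C[C@]1(c2ccc(CCOCc3ccccc3)o2)CCCC(C=O)=C1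
F6 | step 5 | aldehyde conjugate adduct (chain on C5 trans to furyl, CHO drawn equatorial) | C[C@]1(c2ccc(CCOCc3ccccc3)o2)CCC[C@@H](C=O)[C@@H]1CCC#C[Si](C)(C)C
F7 | step 5 | C4-quaternary aldehyde (CHO axial, methyl equatorial) | C[C@]1(c2ccc(CCOCc3ccccc3)o2)CCC[C@](C)(C=O)[C@@H]1CCC#C[Si](C)(C)C
F8 | step 5 | C4-quaternary carboxylic acid (free acid of 16) | C[C@]1(c2ccc(CCOCc3ccccc3)o2)CCC[C@](C)(C(=O)O)[C@@H]1CCC#C[Si](C)(C)C
F9 | step 14 | β-hydroxysilane (8β-hydroxy, 8α-CH2SiMe2(OiPr)) | C[C@@]12CCC[C@]3(C)C(=O)O[C@H](C[C@@](O)(C[Si](C)(C)OC(C)C)[C@]14CC[C@]1(CCOC1=O)O4)[C@H]23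
F10 | step 14 | 8β,17-diol | C[C@@]12CCC[C@]3(C)C(=O)O[C@H](C[C@@](O)(CO)[C@]14CC[C@]1(CCOC1=O)O4)[C@H]23
F11 | step 14 | 8β-hydroxy 17-tosylate | C[C@@]12CCC[C@]3(C)C(=O)O[C@H](C[C@@](O)(COS(=O)(=O)c5ccc(C)cc5)[C@]14CC[C@]1(CCOC1=O)O4)[C@H]23
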